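## Structural features

The target is built on a 6-oxabicyclo[3.2.1]octane: a cyclohexane (Ca–Cc–Ch–Cg–Cb–Cd) whose 1,3-related carbons Ca and Cb are spanned by the ether unit Ce–O, so that Cd is the one-atom bridge. Labels: Ca is the quaternary carbon carrying the ether CH2 (Ce) and the dienyl chain; Cb the ether carbon carrying the CH(CH3)CHO arm (its CH is C-alpha); Cc the C(CH3)OH carbon; Cd the CH with the 3-hydroxypropyl arm; Cg and Ch the ring CH2 groups next to Cb and Cc. Four contiguous ring stereocentres (Cc, Ca, Cd, Cb), three of them fully substituted, adjoin the exocyclic C-alpha. Two further stereocentres lie in a remote (1R,5S)-2,5,6,6-tetramethylcyclohex-2-enyl ring (the cis-α-irone pattern), tied to Ca through two methylenes and an (E,E)-diene. Fragile groups are the α-stereogenic β-alkoxy aldehyde (epimerisation, base-induced opening of the ether), the skipped triene with its doubly allylic ring C–H (acid, quinone oxidants, singlet oxygen) and the tertiary alcohol beside the quaternary carbon. The real difficulty is the congested Cc–Ca–Cd–Cb array, with two tertiary C–O bonds and no neighbouring carbonyl to guide their formation. The two tertiary oxygens on Cb and Cc are 1,4 and cis on the carbocycle and lie on the face that also holds Ce and the Cd side chain. One molecule of O2 added across a diene Cc=Ch–Cg=Cb can therefore supply both, after which the Cb oxygen closes onto Ce.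

## Logic of the disconnections

36 ⇒ 35 ⇒ 34 ⇒ 33. No skeletal bond is cut; the aldehyde goes back to a primary alcohol and the free hydroxyls to silyl ethers. The reason is that the β-alkoxy aldehyde then exists only in the last two operations. The demand is an order of unmasking: the C-alpha CH2O group must be freed before the propyl hydroxyl and without oxidants that attack the triene. This is why a triethylsilyl/tert-butyldimethylsilyl pair is used and not a benzyl-type ether.

33 ⇒ 25 + 31. The cut is the sp3–sp2 bond between the second methylene of the Ca arm and the trisubstituted alkene. It splits the molecule into a core and a side-chain fragment of similar size, with both alkene geometries already fixed in 31. The forward step needs a primary alkylzinc that tolerates the ethers. The tertiary hydroxyl on Cc is masked as a trimethylsilyl ether so that it can neither displace the iodide nor quench the zinc reagent.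

31 ⇒ 29 ⇒ 27 ⇒ 26. The C–I and C–CH3 bonds are removed together (carbometalation), the alkyne goes back to a methyl ketone, and 27 is traced to 26 by separation of stereoisomers. The gain is a commercial carbon skeleton. The demands are syn, terminal-selective carboalumination, no epimerisation of the doubly allylic ring CH, and a working resolution, since 26 is racemic and a cis/trans mixture.

25 ⇒ 24 ⇒ 23. These are functional-group changes only: iodide from alcohol from pivalate. The pivalate must be the only ester in 23.

23 ⇒ 20. The Ce–O bond is cut. The ether oxygen is already on Cb, cis to CH2OH, so the bicycle simplifies to a monocyclic triol. The forward step must activate only the neopentyl primary hydroxyl and close through the Cb hydroxyl without an alkoxide at Cc, which could trigger 1,3-diol monosulfonate fragmentation.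

20 ⇒ 19 ⇒ 17 + 18. The Cb–O and Cc–O bonds are cut, by way of the O–O bridged 19. This removes two tertiary stereocentres at once and returns a planar diene. The demand is facial selectivity: oxygen must add syn to CH2OH and to the Cd chain.

17 ⇒ 16 ⇒ 15. The two hydroxylated arms on Ca are traced to one γ-lactone. This replaces an awkward α-(2-oxyethyl) acetoacetate by a cyclic β-keto ester equivalent and postpones the differentiation of the arms. The forward demand is selective acylation of the unhindered primary hydroxyl in 16 over the neopentyl one.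

15 ⇒ 14 ⇒ 13. The diene is traced to an enone through its dienyl triflate; Cb returns to sp3. The demand is regioselective α′-enolisation at the tertiary Cb–H.

13 ⇒ 12 ⇒ 10 ⇒ 7 + 8. The Cb–C-alpha bond is cut. A branched allylation sets C-alpha under catalyst control, and one carbon is then excised to give the CH2O group. The demands are branched regioselectivity and the correct face at the allyl carbon; the configuration created at Cb is irrelevant because Cb becomes sp2 in 14.

7 ⇒ 4 + 5. Ca–Cd (Michael) and Cc=Ch (aldol condensation) are cut. The carbocycle and its two lasting stereocentres come from an achiral enone and a racemic, enolisable keto lactone. The demands are enantio- and diastereocontrol (lactone carbonyl cis to the Cd chain) and the Hagemann-type aldol regiochemistry.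

4 ⇒ 2 + 3, and 2 ⇒ 1. The enone C=C is cut by cross-metathesis and the silyl ether is removed, reaching two commodity chemicals.

## Other disconnections considered

Alternative 1: The cut is the Cd–Cb bond. A seven-membered cyclic ether already holding Ca, Ce, O, Cb, Cg, Ch and Cc carries an exocyclic β-alkoxyacrylate at Cb and a xanthate on the side-chain carbinol (oxepane xanthate A2). Tin hydride generates a secondary radical at Cd, which adds to Cb and closes the tetrahydrofuran (5-exo) and the carbocycle together, giving the bridged ester A1.
- In its favour: it forms a C–C bond and two rings in one step, more skeletal construction than the chosen key step, and on this point it is the better plan. Either carbinol epimer converges on one radical. The ether is in place before the congested centres are joined, so no late displacement at a neopentyl carbon is needed. It needs no peroxide.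
- Against it: C-alpha is set by hydrogen transfer to an α-ester radical, a weak control element where the chosen plan uses a catalyst. The Cd chain must end up syn to the ether bridge in a transannular transition state that is hard to predict. The oxepane with its Ca and Cc stereocentres and a fully substituted enol ether must be built first. Afterwards the ester has to be reduced to the aldehyde and the allyl group extended through a carbonyl olefination, which controls the trisubstituted alkene less well than coupling of a preformed (E)-iodide. Stoichiometric tin is required.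
- Step economy is expected to be similar or somewhat worse.

Alternative 2: The cuts are Cb–O and Ca–Ce. The bicyclo[3.1.0]hexanone keto ester A4 (Ca as acceptor carbon, Cb as isopropenyl-bearing donor, Cd as third ring carbon) is activated by Sn(OTf)2 and takes up formaldehyde A5 across the internal Ca–Cb bond. The tetrahydrofuran forms and the five-membered ketone grows into the six-membered ring of A3.
- In its favour: a C–C bond, a C–O bond, one ring and a ring expansion arise in one operation, and the cis bridge is enforced geometrically. The relative configuration of Ca, Cb and Cd comes from a stereospecific cyclopropanation, which is more secure than a diastereoselective Michael addition, and on this point the alternative is the better plan.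
- Against it: formaldehyde is a capricious partner. The donor is a vinyl-substituted tertiary carbon, so attack at the allyl terminus and cleavage of the external Ca–Cd bond compete. A3 still lacks the Cc methyl carbinol (addition next to a quaternary centre under substrate control), C-alpha (hydroboration of an isopropenyl group under substrate control) and two carbons of the Ca arm.
- Three stereochemical problems are left for late substrate-controlled steps, where the chosen plan settles Cc in the key step and C-alpha by catalyst. The front end would be shorter and the back end longer.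

Alternative 3: The cut is Ce–O, made from a methyl group. The tertiary alcohol A7, with an axial methyl on Ca, is converted into its hypoiodite (PhI(OAc)2, I2, light). The alkoxyl radical abstracts a δ-hydrogen from the methyl, and the iodinated carbon is displaced by the oxygen to give A6.
- In its favour: no differentiated CH2OH has to be carried, the quaternary centre then bears only methyl and an acetate arm and is easier to make, and the 1,3-diaxial O/CH3 geometry is ideal for hydrogen transfer. It avoids substitution at a neopentyl carbon and is on this point the equal or the better of the chosen closure.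
- Against it: a tertiary alkoxyl radical flanked by three substituted carbons can fragment (β-scission toward C-alpha or into the ring). The second carbon of the propyl chain offers a competing δ-hydrogen. Above all, A7 already needs both tertiary oxygens with the right relative configuration, so the central problem that the singlet-oxygen step solves in one stroke is only moved upstream, probably into two separate carbonyl additions. The route would be longer.

Key step: step 11

Assumptions: commercial α-irone is taken to be the racemic cis/trans mixture, so the (2S,6R)-cis isomer must be separated from it (step 16). For each chiral catalyst the antipode that gives the drawn configuration is used, and this must be confirmed on the first run.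

## Steps

Step 1
Reactants: 1 pent-4-en-1-ol
Product: 2 tert-butyldimethyl(pent-4-en-1-yloxy)silane
Conditions: TBSCl, imidazole, CH2Cl2, 0 °C to rt
Reagents that add atoms: tert-butyldimethylsilyl chloride, CC(C)(C)[Si](C)(C)Cl
Why: Routine silylation of a primary alcohol; the ether prevents oxa-Michael cyclisation onto the enone made next and is kept until the last step.

Step 2
Reactants: 2 tert-butyldimethyl(pent-4-en-1-yloxy)silane; 3 but-3-en-2-one
Product: 4 (E)-7-[(tert-butyldimethylsilyl)oxy]hept-3-en-2-one
Conditions: second-generation Hoveyda–Grubbs catalyst (2 mol %), CH2Cl2, 40 °C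
Reagents that add atoms: none
Why: Olefin cross-metathesis of a terminal alkene with an electron-poor vinyl ketone is selective for the cross product and gives the (E)-enone under thermodynamic control, with loss of ethene.

Step 3
Reactants: 4 (E)-7-[(tert-butyldimethylsilyl)oxy]hept-3-en-2-one; 5 3-acetyloxolan-2-one
Product: 7 6-methyl-10-[3-(tert-butyldimethylsilyloxy)propyl]-2-oxaspiro[4.5]dec-6-ene-1,8-dione (lactone carbonyl cis to the C10 chain), via Michael adduct 6 (not isolated)
Conditions: 9-amino-9-deoxy-epi-quinine (20 mol %), 2-FC6H4CO2H (40 mol %), toluene, rt; then pyrrolidine, AcOH, 50 °C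
Reagents that add atoms: none
Why: Asymmetric Robinson annulation: the primary amine activates the (E)-enone as an iminium ion while the quinuclidine delivers the enol of the cyclic β-keto lactone, setting Ca and Cd in the Michael event. The less hindered chain methyl ketone then condenses as its enamine onto the acetyl carbonyl (Hagemann-type regiochemistry), closing the cyclohexenone.

Step 4
Reactants: 7 spiro enone; 8 (E)-but-2-en-1-yl methyl carbonate
Product: 10 9-[(2R)-but-3-en-2-yl]-6-methyl-10-[3-(tert-butyldimethylsilyloxy)propyl]-2-oxaspiro[4.5]dec-6-ene-1,8-dione, via silyl dienol ether 9 (not isolated)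
Conditions: LiN(i-Pr)2, TMSCl, THF, −78 °C; then 8, [Ir(cod)Cl]2 (2 mol %), BINOL-derived bis(1-phenylethyl)amine phosphoramidite (4 mol %), CsF, ZnF2, DME, 50 °C
Reagents that add atoms: none
Why: Kinetic α′-deprotonation gives the cross-conjugated enolate, trapped as 9; the fluoride-released enolate attacks the (π-allyl)iridium complex at its substituted terminus (iridium-catalysed branched allylic alkylation of an enone-derived silyl dienol ether). The phosphoramidite antipode fixes C-alpha; the new Cb centre, expected trans to the Cd chain, is erased in step 7.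

Step 5
Reactants: 10 crotylated enone
Product: 12 9-[(2S)-1-hydroxypropan-2-yl]-6-methyl-10-[3-(tert-butyldimethylsilyloxy)propyl]-2-oxaspiro[4.5]dec-6-ene-1,8-dione, via keto aldehyde 11 (not isolated)
Conditions: K2OsO4·2H2O (2 mol %), NaIO4, 2,6-lutidine, dioxane/H2O, rt; then NaBH4, MeOH/CH2Cl2, −78 °C
Reagents that add atoms: sodium periodate, [Na+].[O-]I(=O)(=O)=O; water, O
Why: Lemieux–Johnson cleavage attacks only the monosubstituted alkene, the trisubstituted enone double bond being electron-poor. At −78 °C borohydride reduces the aldehyde faster than the conjugated ketone or the lactone, and the lutidine buffer protects C-alpha from enolisation.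

Step 6
Reactants: 12 hydroxy enone
Product: 13 6-methyl-10-[3-(tert-butyldimethylsilyloxy)propyl]-9-[(2S)-1-(triethylsilyloxy)propan-2-yl]-2-oxaspiro[4.5]dec-6-ene-1,8-dione
Conditions: TESCl, imidazole, CH2Cl2, 0 °C
Reagents that add atoms: chlorotriethylsilane, CC[Si](Cl)(CC)CC
Why: Silylation of the only free hydroxyl; the triethylsilyl ether can later be removed in the presence of the tert-butyldimethylsilyl ether without oxidants.

Step 7
Reactants: 13 silyl-protected enone
Product: 14 6-methyl-1-oxo-10-[3-(tert-butyldimethylsilyloxy)propyl]-9-[(2S)-1-(triethylsilyloxy)propan-2-yl]-2-oxaspiro[4.5]deca-6,8-dien-8-yl trifluoromethanesulfonate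
Conditions: LiN(i-Pr)2, THF, −78 °C; then N-(5-chloropyridin-2-yl)triflimide, −78 to 0 °C
Reagents that add atoms: N-(5-chloropyridin-2-yl)bis(trifluoromethanesulfonyl)imide, O=S(=O)(N(c1ccc(Cl)cn1)S(=O)(=O)C(F)(F)F)C(F)(F)F
Why: Kinetic deprotonation of the single α′-hydrogen (Cb–H), as with other 6-substituted cyclohex-2-enones, and O-sulfonylation give the 2-triflyloxy-1,3-diene; the lactone has no α-hydrogen and Cb becomes sp2.

Step 8
Reactants: 14 dienyl triflate
Product: 15 6-methyl-10-[3-(tert-butyldimethylsilyloxy)propyl]-9-[(2S)-1-(triethylsilyloxy)propan-2-yl]-2-oxaspiro[4.5]deca-6,8-dien-1-one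
Conditions: Pd(OAc)2 (5 mol %), PPh3, HCO2H, Bu3N, DMF, 60 °C
Reagents that add atoms: none
Why: Palladium-catalysed formate reduction of an alkenyl triflate (oxidative addition, decarboxylation of formate to a hydride, reductive elimination) replaces C–OTf by C–H without moving the double bonds, giving the Cc=Ch–Cg=Cb diene.

Step 9
Reactants: 15 spiro lactone diene
Product: 16 2-[1-(hydroxymethyl)-2-methyl-6-[3-(tert-butyldimethylsilyloxy)propyl]-5-[(2S)-1-(triethylsilyloxy)propan-2-yl]cyclohexa-2,4-dien-1-yl]ethanol
Conditions: LiAlH4, THF, 0 °C
Reagents that add atoms: none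
Why: Hydride reduction of the lactone to the 1,4-diol; the diene and silyl ethers are inert, and the quaternary Ca blocks aromatisation.

Step 10
Reactants: 16 diene diol
Product: 17 2-[1-(hydroxymethyl)-2-methyl-6-[3-(tert-butyldimethylsilyloxy)propyl]-5-[(2S)-1-(triethylsilyloxy)propan-2-yl]cyclohexa-2,4-dien-1-yl]ethyl pivalate
Conditions: PivCl (1.05 equiv), pyridine, CH2Cl2, −20 to 0 °C
Reagents that add atoms: pivaloyl chloride, CC(C)(C)C(Cl)=O
Why: The bulky acyl chloride esterifies the unhindered primary hydroxyl of the two-carbon arm far faster than the neopentyl CH2OH. This leaves the hydrogen-bond donor on the face that must be oxygenated and puts a bulky ester on the opposite face.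

Step 11
Reactants: 17 diene pivalate with free CH2OH on Ca; 18 dioxygen
Product: 19 2-[7-(hydroxymethyl)-1-methyl-8-[3-(tert-butyldimethylsilyloxy)propyl]-4-[1-(triethylsilyloxy)propan-2-yl]-2,3-dioxabicyclo[2.2.2]oct-5-en-7-yl]ethyl pivalate
Conditions: O2, tetraphenylporphyrin (0.5 mol %), visible light, CH2Cl2, −40 °C
Reagents that add atoms: none
Why: The porphyrin sensitises ground-state oxygen to singlet oxygen, which adds to the ring-locked s-cis diene Cc=Ch–Cg=Cb in a concerted suprafacial (4+2) cycloaddition. The closest known reaction type is the dye-sensitised photooxygenation of 1,4-dialkylcyclohexa-1,3-dienes to ascaridole-type endoperoxides. The one ring closed, the 1,2-dioxine of the 2,3-dioxabicyclo[2.2.2]oct-5-ene, is formed by a [4πs+2πs] cycloaddition that makes the Cb–O and Cc–O bonds on the same face. The cis-1,4 relation of the new stereocentres Cb and Cc follows from that suprafacial mode. Their sense relative to Ca and Cd depends on the face attacked. Two substrate elements are meant to direct oxygen to the face of CH2OH and the Cd chain: a hydrogen bond from the free hydroxyl to the developing peroxy terminus, favoured by the non-polar solvent and low temperature, and the pseudoaxial pivaloyloxyethyl arm covering the other face. The step also needs cycloaddition to outrun the ene reaction, which the fixed s-cis geometry and dialkyl substitution of the diene provide, and chemoselectivity, which holds because the silyl ethers and the ester have no reactive π-system. The facial outcome is not secured by precedent for a homoallylic hydroxyl and must be checked.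

Step 12
Reactants: 19 endoperoxide
Product: 20 2-[2,5-dihydroxy-1-(hydroxymethyl)-2-methyl-6-[3-(tert-butyldimethylsilyloxy)propyl]-5-[1-(triethylsilyloxy)propan-2-yl]cyclohexyl]ethyl pivalate (both tertiary hydroxyls cis to CH2OH)
Conditions: H2 (1 atm), PtO2 (5 mol %), EtOAc, rt
Reagents that add atoms: none
Why: Catalytic hydrogenation cleaves the O–O bond and saturates the ring double bond without touching either C–O bond, as in the conversion of ascaridole into the cis-1,4-diol. Platinum in a neutral aprotic solvent limits allylic hydrogenolysis and silyl ether loss.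

Step 13
Reactants: 20 triol
Product: 23 2-[2-methyl-8-[3-(tert-butyldimethylsilyloxy)propyl]-5-[1-(triethylsilyloxy)propan-2-yl]-2-(trimethylsilyloxy)-6-oxabicyclo[3.2.1]octan-1-yl]ethyl pivalate, via primary triflate 21 (not isolated), via hydroxy ether 22 (not isolated)
Conditions: Tf2O (1.05 equiv), 2,6-lutidine, CH2Cl2, −78 to 0 °C; then TMSOTf, −78 to 0 °C
Reagents that add atoms: trimethylsilyl trifluoromethanesulfonate, C[Si](C)(C)OS(=O)(=O)C(F)(F)F
Why: At −78 °C only the primary hydroxyl is sulfonylated. On warming, the cis-1,3-related Cb hydroxyl displaces the neopentyl triflate in a 5-exo-tet etherification that needs no alkoxide, so fragmentation through a Cc alkoxide is avoided and the four-membered alternative from Cc–OH cannot compete. The remaining tertiary hydroxyl is then silylated in the same flask so that it cannot attack the iodide made in step 15.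

Step 14
Reactants: 23 bridged ether pivalate
Product: 24 2-[2-methyl-8-[3-(tert-butyldimethylsilyloxy)propyl]-5-[1-(triethylsilyloxy)propan-2-yl]-2-(trimethylsilyloxy)-6-oxabicyclo[3.2.1]octan-1-yl]ethanol
Conditions: i-Bu2AlH, CH2Cl2, −78 °C
Reagents that add atoms: none
Why: Reductive cleavage of the only ester; all three silyl ethers and the cyclic ether are stable to the hydride and to a neutral tartrate work-up.

Step 15
Reactants: 24 primary alcohol
Product: 25 1-(2-iodoethyl)-2-methyl-8-[3-(tert-butyldimethylsilyloxy)propyl]-5-[1-(triethylsilyloxy)propan-2-yl]-2-(trimethylsilyloxy)-6-oxabicyclo[3.2.1]octane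
Conditions: I2, PPh3, imidazole, CH2Cl2, 0 °C
Reagents that add atoms: iodine, II
Why: Appel-type iodination of an unhindered primary alcohol (the carbinol carbon is two atoms from the quaternary centre); imidazole buffers the acid and protects the silyl ethers.

Step 16
Reactants: 26 α-irone (commercial mixture of racemic cis and trans isomers)
Product: 27 (E)-4-[(1R,5S)-2,5,6,6-tetramethylcyclohex-2-en-1-yl]but-3-en-2-one ((2S,6R)-cis-α-irone)
Conditions: preparative supercritical-fluid chromatography, amylose tris(3,5-dimethylphenylcarbamate) on silica, CO2/i-PrOH, 35 °C (cis/trans pre-separation on AgNO3-impregnated silica if needed)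
Reagents that add atoms: none
Why: No bond changes; the four stereoisomers are separated physically, the diastereomers by their different polarity and the enantiomers on the polysaccharide phase. The wanted isomer is assigned by chiroptical comparison with cis-α-irone of known configuration.

Step 17
Reactants: 27 (2S,6R)-cis-α-irone
Product: 29 (E)-4-[(1R,5S)-2,5,6,6-tetramethylcyclohex-2-en-1-yl]but-3-en-1-yne, via enol phosphate 28 (not isolated)
Conditions: LiN(i-Pr)2, THF, −78 °C; ClP(O)(OEt)2; then LiN(i-Pr)2 (2.2 equiv), −78 to 0 °C; aq. NH4Cl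
Reagents that add atoms: none
Why: One-flask conversion of a methyl ketone into a terminal alkyne: kinetic enolisation at the methyl group, O-phosphorylation, then amide-induced elimination. The base is kept at or below 0 °C so that the doubly allylic ring hydrogen is not abstracted.

Step 18
Reactants: 29 enyne
Product: 31 (1E,3E)-1-iodo-2-methyl-4-[(1R,5S)-2,5,6,6-tetramethylcyclohex-2-en-1-yl]buta-1,3-diene, via alkenylalane 30 (not isolated)
Conditions: Me3Al, Cp2ZrCl2 (25 mol %), CH2Cl2, 0 °C to rt; then I2, THF, −30 °C
Reagents that add atoms: trimethylaluminium, C[Al](C)C; iodine, II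
Why: Zirconium-catalysed carboalumination adds methyl and aluminium syn across the terminal alkyne, with aluminium on the terminal carbon, as known for conjugated enynes of the ionone series. Iodinolysis with retention gives the (E)-iodide.

Step 19
Reactants: 25 alkyl iodide; 31 dienyl iodide
Product: 33 silyl-protected coupling product (Cc–OSiMe3; C-alpha CH2OSiEt3; propyl OSi(t-Bu)Me2), via alkylzinc iodide 32 (not isolated)
Conditions: Zn dust, LiCl, THF, 40 °C; then 31, PdCl2(dppf) (5 mol %), THF, rt
Reagents that add atoms: none
Why: Zinc inserts into the primary C–I bond without touching the ethers, and Negishi coupling joins the alkylzinc to the alkenyl iodide with retention of both alkene geometries; the bidentate ligand disfavours β-hydride elimination.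

Step 20
Reactants: 33 silyl-protected coupling product
Product: 34 diol with free C-alpha CH2OH and free Cc–OH, propyl arm still silylated
Conditions: PPTS, MeOH/CH2Cl2, 0 °C
Reagents that add atoms: none
Why: Mild acid methanolysis removes the primary triethylsilyl and tertiary trimethylsilyl ethers much faster than the primary tert-butyldimethylsilyl ether, and is too weak to isomerise the triene.

Step 21
Reactants: 34 diol
Product: 35 aldehyde with silylated propyl arm
Conditions: Dess–Martin periodinane, NaHCO3, CH2Cl2, 0 °C
Reagents that add atoms: none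
Why: Buffered Dess–Martin oxidation converts the single primary alcohol into the aldehyde; the tertiary alcohol cannot be oxidised, and the neutral medium avoids epimerisation at C-alpha and β-elimination of the ether oxygen.

Step 22
Reactants: 35 silyl-protected aldehyde
Product: 36 (2S)-2-[(1S,2S,5R,8S)-2-hydroxy-8-(3-hydroxypropyl)-2-methyl-1-[(3E,5E)-4-methyl-6-[(1R,5S)-2,5,6,6-tetramethylcyclohex-2-en-1-yl]hexa-3,5-dien-1-yl]-6-oxabicyclo[3.2.1]octan-5-yl]propanal (CNP0419303.1)
Conditions: HF·pyridine, pyridine, THF, 0 °C
Reagents that add atoms: none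
Why: Buffered fluoride cleaves the remaining silyl ether under slightly acidic conditions, which spare the β-alkoxy aldehyde from base-induced epimerisation and ring opening.

## Compound list

1 | pent-4-en-1-ol | C=CCCCO | starting material
2 | tert-butyldimethyl(pent-4-en-1-yloxy)silane | C=CCCCO[Si](C)(C)C(C)(C)C | intermediate
3 | but-3-en-2-one | C=CC(C)=O | starting material
4 | (E)-7-[(tert-butyldimethylsilyl)oxy]hept-3-en-2-one | CC(=O)/C=C/CCCO[Si](C)(C)C(C)(C)C | intermediate
5 | 3-acetyloxolan-2-one (2-acetylbutyrolactone, racemic) | CC(=O)C1CCOC1=O | starting material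
6 | 3-acetyl-3-{7-[(tert-butyldimethylsilyl)oxy]-2-oxoheptan-4-yl}oxolan-2-one (Ca and Cd as drawn) | CC(=O)C[C@@H](CCCO[Si](C)(C)C(C)(C)C)[C@@]1(C(C)=O)CCOC1=O | intermediate (not isolated)
7 | 6-methyl-10-[3-(tert-butyldimethylsilyloxy)propyl]-2-oxaspiro[4.5]dec-6-ene-1,8-dione (lactone C=O cis to the C10 chain) | CC1=CC(=O)C[C@@H](CCCO[Si](C)(C)C(C)(C)C)[C@]12CCOC2=O | intermediate
8 | (E)-but-2-en-1-yl methyl carbonate | C/C=C/COC(=O)OC | starting material
9 | 8-trimethylsilyloxy-6,8-diene (silyl dienol ether of 7) | CC1=CC(O[Si](C)(C)C)=C[C@@H](CCCO[Si](C)(C)C(C)(C)C)[C@]12CCOC2=O | intermediate (not isolated)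
10 | 9-[(2R)-but-3-en-2-yl]-6-methyl-10-[3-(tert-butyldimethylsilyloxy)propyl]-2-oxaspiro[4.5]dec-6-ene-1,8-dione (C9 trans to C10 chain) | CC1=CC(=O)[C@H]([C@H](C)C=C)[C@@H](CCCO[Si](C)(C)C(C)(C)C)[C@]12CCOC2=O | intermediate
11 | (2S)-2-[6-methyl-1,8-dioxo-10-[3-(tert-butyldimethylsilyloxy)propyl]-2-oxaspiro[4.5]dec-6-en-9-yl]propanal | CC1=CC(=O)[C@H]([C@H](C)C=O)[C@@H](CCCO[Si](C)(C)C(C)(C)C)[C@]12CCOC2=O | intermediate (not isolated)
12 | 9-[(2S)-1-hydroxypropan-2-yl]-6-methyl-10-[3-(tert-butyldimethylsilyloxy)propyl]-2-oxaspiro[4.5]dec-6-ene-1,8-dione | CC1=CC(=O)[C@H]([C@H](C)CO)[C@@H](CCCO[Si](C)(C)C(C)(C)C)[C@]12CCOC2=O | intermediate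
13 | 6-methyl-10-[3-(tert-butyldimethylsilyloxy)propyl]-9-[(2S)-1-(triethylsilyloxy)propan-2-yl]-2-oxaspiro[4.5]dec-6-ene-1,8-dione | CC1=CC(=O)[C@H]([C@H](C)CO[Si](CC)(CC)CC)[C@@H](CCCO[Si](C)(C)C(C)(C)C)[C@]12CCOC2=O | intermediate
14 | 6-methyl-1-oxo-10-[3-(tert-butyldimethylsilyloxy)propyl]-9-[(2S)-1-(triethylsilyloxy)propan-2-yl]-2-oxaspiro[4.5]deca-6,8-dien-8-yl trifluoromethanesulfonate | CC1=CC(OS(=O)(=O)C(F)(F)F)=C([C@H](C)CO[Si](CC)(CC)CC)[C@@H](CCCO[Si](C)(C)C(C)(C)C)[C@]12CCOC2=O | intermediate
15 | 6-methyl-10-[3-(tert-butyldimethylsilyloxy)propyl]-9-[(2S)-1-(triethylsilyloxy)propan-2-yl]-2-oxaspiro[4.5]deca-6,8-dien-1-one | CC1=CC=C([C@H](C)CO[Si](CC)(CC)CC)[C@@H](CCCO[Si](C)(C)C(C)(C)C)[C@]12CCOC2=O | intermediate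
16 | 2-[1-(hydroxymethyl)-2-methyl-6-[3-(tert-butyldimethylsilyloxy)propyl]-5-[(2S)-1-(triethylsilyloxy)propan-2-yl]cyclohexa-2,4-dien-1-yl]ethanol (CH2OH cis to the C6 chain) | OCC[C@]1(CO)C(C)=CC=C([C@H](C)CO[Si](CC)(CC)CC)[C@H]1CCCO[Si](C)(C)C(C)(C)C | intermediate
17 | 2-[1-(hydroxymethyl)-2-methyl-6-[3-(tert-butyldimethylsilyloxy)propyl]-5-[(2S)-1-(triethylsilyloxy)propan-2-yl]cyclohexa-2,4-dien-1-yl]ethyl pivalate | CC(C)(C)C(=O)OCC[C@]1(CO)C(C)=CC=C([C@H](C)CO[Si](CC)(CC)CC)[C@H]1CCCO[Si](C)(C)C(C)(C)C | intermediate (precursor of the key step)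
18 | dioxygen (used as photosensitised singlet oxygen) | O=O | starting material
19 | 2-[7-(hydroxymethyl)-1-methyl-8-[3-(tert-butyldimethylsilyloxy)propyl]-4-[1-(triethylsilyloxy)propan-2-yl]-2,3-dioxabicyclo[2.2.2]oct-5-en-7-yl]ethyl pivalate (peroxide bridge syn to CH2OH and to the C8 chain) | CC(C)(C)C(=O)OCC[C@]1(CO)[C@@]2(C)OO[C@@](C=C2)([C@H](C)CO[Si](CC)(CC)CC)[C@H]1CCCO[Si](C)(C)C(C)(C)C | intermediate (product of the key step)
20 | 2-[2,5-dihydroxy-1-(hydroxymethyl)-2-methyl-6-[3-(tert-butyldimethylsilyloxy)propyl]-5-[1-(triethylsilyloxy)propan-2-yl]cyclohexyl]ethyl pivalate (the three oxygens on C1-CH2, C2 and C5 cis) | CC(C)(C)C(=O)OCC[C@]1(CO)[C@@](C)(O)CC[C@](O)([C@H](C)CO[Si](CC)(CC)CC)[C@H]1CCCO[Si](C)(C)C(C)(C)C | intermediate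
21 | primary triflate of 20 | CC(C)(C)C(=O)OCC[C@]1(COS(=O)(=O)C(F)(F)F)[C@@](C)(O)CC[C@](O)([C@H](C)CO[Si](CC)(CC)CC)[C@H]1CCCO[Si](C)(C)C(C)(C)C | intermediate (not isolated)
22 | 2-[(1S,2S,5R,8S)-2-hydroxy-2-methyl-8-[3-(tert-butyldimethylsilyloxy)propyl]-5-[1-(triethylsilyloxy)propan-2-yl]-6-oxabicyclo[3.2.1]octan-1-yl]ethyl pivalate | CC(C)(C)C(=O)OCC[C@]12CO[C@]([C@H](C)CO[Si](CC)(CC)CC)(CC[C@]1(C)O)[C@H]2CCCO[Si](C)(C)C(C)(C)C | intermediate (not isolated)
23 | 2-[(1S,2S,5R,8S)-2-methyl-8-[3-(tert-butyldimethylsilyloxy)propyl]-5-[1-(triethylsilyloxy)propan-2-yl]-2-(trimethylsilyloxy)-6-oxabicyclo[3.2.1]octan-1-yl]ethyl pivalate | CC(C)(C)C(=O)OCC[C@]12CO[C@]([C@H](C)CO[Si](CC)(CC)CC)(CC[C@]1(C)O[Si](C)(C)C)[C@H]2CCCO[Si](C)(C)C(C)(C)C | intermediate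
24 | 2-[(1S,2S,5R,8S)-2-methyl-8-[3-(tert-butyldimethylsilyloxy)propyl]-5-[1-(triethylsilyloxy)propan-2-yl]-2-(trimethylsilyloxy)-6-oxabicyclo[3.2.1]octan-1-yl]ethanol | OCC[C@]12CO[C@]([C@H](C)CO[Si](CC)(CC)CC)(CC[C@]1(C)O[Si](C)(C)C)[C@H]2CCCO[Si](C)(C)C(C)(C)C | intermediate
25 | (1S,2S,5R,8S)-1-(2-iodoethyl)-2-methyl-8-[3-(tert-butyldimethylsilyloxy)propyl]-5-[1-(triethylsilyloxy)propan-2-yl]-2-(trimethylsilyloxy)-6-oxabicyclo[3.2.1]octane | ICC[C@]12CO[C@]([C@H](C)CO[Si](CC)(CC)CC)(CC[C@]1(C)O[Si](C)(C)C)[C@H]2CCCO[Si](C)(C)C(C)(C)C | intermediate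
26 | α-irone, commercial mixture of racemic cis and trans isomers | CC1=CCC(C)C(C)(C)C1/C=C/C(C)=O | starting material
27 | (E)-4-[(1R,5S)-2,5,6,6-tetramethylcyclohex-2-en-1-yl]but-3-en-2-one ((2S,6R)-cis-α-irone) | CC1=CC[C@H](C)C(C)(C)[C@@H]1/C=C/C(C)=O | intermediate
28 | diethyl (E)-4-[(1R,5S)-2,5,6,6-tetramethylcyclohex-2-en-1-yl]buta-1,3-dien-2-yl phosphate | CC1=CC[C@H](C)C(C)(C)[C@@H]1/C=C/C(=C)OP(=O)(OCC)OCC | intermediate (not isolated)
29 | (E)-4-[(1R,5S)-2,5,6,6-tetramethylcyclohex-2-en-1-yl]but-3-en-1-yne | CC1=CC[C@H](C)C(C)(C)[C@@H]1/C=C/C#C | intermediate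
30 | dimethyl[(1E,3E)-2-methyl-4-[(1R,5S)-2,5,6,6-tetramethylcyclohex-2-en-1-yl]buta-1,3-dien-1-yl]alane | CC1=CC[C@H](C)C(C)(C)[C@@H]1/C=C/C(C)=C/[Al](C)C | intermediate (not isolated)
31 | (1E,3E)-1-iodo-2-methyl-4-[(1R,5S)-2,5,6,6-tetramethylcyclohex-2-en-1-yl]buta-1,3-diene | CC1=CC[C@H](C)C(C)(C)[C@@H]1/C=C/C(C)=C/I | intermediate
32 | alkylzinc iodide from 25 | I[Zn]CC[C@]12CO[C@]([C@H](C)CO[Si](CC)(CC)CC)(CC[C@]1(C)O[Si](C)(C)C)[C@H]2CCCO[Si](C)(C)C(C)(C)C | intermediate (not isolated)
33 | fully silylated coupling product (Cc–OSiMe3, C-alpha CH2OSiEt3, propyl OSi(t-Bu)Me2) | CC1=CC[C@H](C)C(C)(C)[C@@H]1/C=C/C(C)=C/CC[C@]12CO[C@]([C@H](C)CO[Si](CC)(CC)CC)(CC[C@]1(C)O[Si](C)(C)C)[C@H]2CCCO[Si](C)(C)C(C)(C)C | intermediate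
34 | diol: free C-alpha CH2OH and Cc–OH, propyl arm silylated | CC1=CC[C@H](C)C(C)(C)[C@@H]1/C=C/C(C)=C/CC[C@]12CO[C@]([C@H](C)CO)(CC[C@]1(C)O)[C@H]2CCCO[Si](C)(C)C(C)(C)C | intermediate
35 | aldehyde with tert-butyldimethylsilyl ether on the propyl arm | CC1=CC[C@H](C)C(C)(C)[C@@H]1/C=C/C(C)=C/CC[C@]12CO[C@]([C@H](C)C=O)(CC[C@]1(C)O)[C@H]2CCCO[Si](C)(C)C(C)(C)C | intermediate
36 | (2S)-2-[(1S,2S,5R,8S)-2-hydroxy-8-(3-hydroxypropyl)-2-methyl-1-[(3E,5E)-4-methyl-6-[(1R,5S)-2,5,6,6-tetramethylcyclohex-2-en-1-yl]hexa-3,5-dien-1-yl]-6-oxabicyclo[3.2.1]octan-5-yl]propanal | CC1=CC[C@H](C)C(C)(C)[C@@H]1/C=C/C(C)=C/CC[C@]12CO[C@]([C@H](C)C=O)(CC[C@]1(C)O)[C@H]2CCCO | target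

## Step count and least certain steps

Total: 22 steps. Longest linear sequence: 19 steps (steps 1–15 and 19–22); steps 16–18 are a three-step side branch.

Step 11 (key step). What may go wrong is poor facial selectivity: oxygen may add anti to the Cd chain. Each face carries one pseudoaxial CH2 substituent, so the outcome rests on the hydrogen bond to the homoallylic hydroxyl. Some ene reaction at the Cc methyl is a minor risk. The fallback sets out from 17. VO(acac)2 and t-BuOOH epoxidise both ring alkenes under covalent direction by the vanadium-bound CH2OH (homoallylic for Cc=Ch, bishomoallylic for Cg=Cb), giving the syn-bis-epoxide F1. LiEt3BH then delivers hydride to the two secondary oxirane carbons Ch and Cg and cleaves the pivalate, giving the tetraol F2. Pivaloylation of the unhindered primary hydroxyl as in step 10 returns to the route at 20.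

Step 3. The Michael addition may be slow and poorly selective, because a quaternary centre is formed next to a tertiary one with a β-alkyl enone; the wrong relative configuration of Ca and Cd or low enantioselectivity would result. The fallback sets out from 4 and 5. The annulation is run without a chiral catalyst (DBU, then pyrrolidine/AcOH), giving 7 together with its enantiomer F3. The enantioselective allylation of step 4 then converts the pair into 10 and the diastereomer F4, which differ in the relation of C-alpha to the ring centres and are separated on silica. The route is rejoined at 10.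

Step 4. Branched selectivity may erode with the small methyl-substituted allyl unit, the free enolate may reopen by retro-Michael reaction at 50 °C and scramble Ca/Cd, fluoride may partly cleave the silyl ether, and the facial sense at C-alpha is set only by the ligand. The fallback sets out from 7. Deprotonation with LiN(SiMe3)2 and transmetalation with CuI give a copper enolate. RhCl(PPh3)3 modified with P(OMe)3 couples it at low temperature with the enantiopure (R)-but-3-en-2-yl methyl carbonate F5, made from commercial (R)-but-3-en-2-ol and methyl chloroformate. Substitution occurs at the carbon that bore the leaving group with net retention, so C-alpha comes from the chiral pool. The route is rejoined at 10.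

Step 7. Deprotonation of the hindered tertiary Cb–H may be slow, so that γ-deprotonation at the Cc methyl competes and gives a regioisomeric triflate. The fallback sets out from 13. NaBH4/CeCl3 gives the allylic alcohol F6 (both carbinol epimers), which is dehydrated with bis[α,α-bis(trifluoromethyl)benzyloxy]diphenylsulfurane. The only sp3 carbon beside the carbinol that carries hydrogen is Cb, so 1,2-elimination gives the same diene and the route is rejoined at 15.

Step 13. A tertiary hydroxyl may be sulfonylated and eliminate, or the neopentyl triflate may fragment or rearrange before the Cb hydroxyl closes the ring. The fallback sets out from 20 and avoids substitution at the neopentyl carbon. Dess–Martin oxidation converts the only primary alcohol into the aldehyde, which is trapped by the cis Cb hydroxyl as the bridged lactol F7. Et3SiH with BF3·OEt2 at −78 °C reduces the derived oxocarbenium ion to the ether. The route is rejoined at 22, which is silylated as in step 13.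

Step 16. Separation of four stereoisomers of a volatile ketone on a preparative scale may be incomplete. The fallback sets out from 26. NaBH4/CeCl3 gives the allylic alcohols, among them the (R)-carbinol F8 of the wanted ring enantiomer; the cis-ring carbinol diastereomers are enriched by chromatography. Acetylation with Burkholderia cepacia lipase and vinyl acetate esterifies only (R)-carbinols, giving the acetate F9, which is separated from the unreacted alcohols and from its ring diastereomer. Methanolysis back to the alcohol and oxidation with MnO2 rejoin the route at 27.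

## Further compounds

F1 | step 11 | syn-bis-epoxide of 17 (both oxiranes on the face of CH2OH) | CC(C)(C)C(=O)OCC[C@]1(CO)[C@@]2(C)O[C@H]2[C@H]2O[C@@]2([C@H](C)CO[Si](CC)(CC)CC)[C@H]1CCCO[Si](C)(C)C(C)(C)C
F2 | step 11 | tetraol (depivaloylated 20) | OCC[C@]1(CO)[C@@](C)(O)CC[C@](O)([C@H](C)CO[Si](CC)(CC)CC)[C@H]1CCCO[Si](C)(C)C(C)(C)C
F3 | step 3 | enantiomer of 7 (second component of the racemate) | CC1=CC(=O)C[C@H](CCCO[Si](C)(C)C(C)(C)C)[C@@]12CCOC2=O
F4 | step 3 | diastereomer of 10 formed from F3 (same C-alpha, enantiomeric ring centres) | CC1=CC(=O)[C@@H]([C@H](C)C=C)[C@H](CCCO[Si](C)(C)C(C)(C)C)[C@@]12CCOC2=O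
F5 | step 4 | (R)-but-3-en-2-yl methyl carbonate | COC(=O)O[C@H](C)C=C
F6 | step 7 | allylic alcohol from 13 (8-hydroxy, both epimers) | CC1=CC(O)[C@H]([C@H](C)CO[Si](CC)(CC)CC)[C@@H](CCCO[Si](C)(C)C(C)(C)C)[C@]12CCOC2=O
F7 | step 13 | bridged lactol (7-hydroxy-6-oxabicyclo[3.2.1]octane, both anomers) | CC(C)(C)C(=O)OCC[C@]12C(O)O[C@]([C@H](C)CO[Si](CC)(CC)CC)(CC[C@]1(C)O)[C@H]2CCCO[Si](C)(C)C(C)(C)C
F8 | step 16 | (2R,3E)-4-[(1R,5S)-2,5,6,6-tetramethylcyclohex-2-en-1-yl]but-3-en-2-ol | CC1=CC[C@H](C)C(C)(C)[C@@H]1/C=C/[C@@H](C)O
F9 | step 16 | (2R,3E)-4-[(1R,5S)-2,5,6,6-tetramethylcyclohex-2-en-1-yl]but-3-en-2-yl acetate | CC1=CC[C@H](C)C(C)(C)[C@@H]1/C=C/[C@@H](C)OC(C)=O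
A1 | alternative 1 | bridged ether ester | C=CC[C@]12CO[C@]([C@H](C)C(=O)OC)(CC[C@]1(C)O[Si](CC)(CC)CC)[C@H]2CCCO[Si](C)(C)C(C)(C)C
A2 | alternative 1 | oxepane xanthate with exocyclic alkoxyacrylate (either carbinol epimer) | C=CC[C@]1(C(OC(=S)SC)CCCO[Si](C)(C)C(C)(C)C)COC(=C(C)C(=O)OC)CC[C@]1(C)O[Si](CC)(CC)CC
A3 | alternative 2 | 6-oxabicyclo[3.2.1]octanone ester | COC(=O)[C@]12CO[C@](C(C)=C)(CCC1=O)[C@H]2CCCO[Si](C)(C)C(C)(C)C
A4 | alternative 2 | bicyclo[3.1.0]hexan-2-one keto ester (side chain exo) | COC(=O)[C@@]12C(=O)CC[C@]1(C(C)=C)[C@H]2CCCO[Si](C)(C)C(C)(C)C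
A5 | alternative 2 | formaldehyde | C=O
A6 | alternative 3 | bridged ether from the methyl group | COC(=O)C[C@]12CO[C@]([C@H](C)CO[Si](C)(C)C(C)(C)C)(CC[C@]1(C)OC(C)=O)[C@H]2CCCO[Si](c1ccccc1)(c1ccccc1)C(C)(C)C
A7 | alternative 3 | tertiary alcohol with axial methyl on Ca | COC(=O)C[C@@]1(C)[C@H](CCCO[Si](c2ccccc2)(c2ccccc2)C(C)(C)C)[C@@](O)([C@H](C)CO[Si](C)(C)C(C)(C)C)CC[C@]1(C)OC(C)=O
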